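A direct plan would build the C17 chain first (four steps), make from its methyl ketone the 3-silyloxy-3-alkylcyclobutanone A1 by dichloroketene [2+2] addition and dechlorination,
expand A1 with acetylene under chiral nickel catalysis to the 5-silyloxycyclohex-2-enone A2, deconjugate the freed hydroxy enone to the β,γ-enone A3,
epoxidise A3 under hydroxyl direction to A4 and open the epoxide by E1cB to the target.
Weakest would be the enantioselective nickel-catalysed insertion of acetylene into the C(O)–CH2 bond of A1: the only source of absolute configuration would be a reaction without precedent, run on material that already carries the whole chain.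
Next, the deconjugation of the enone through its dienolate would run against thermodynamics on late material, with α′-deprotonation, loss of the β-oxygen and aromatisation as competitors, and A3 could only be used crude.
Third, the four chain-building steps at the start would add no complexity to the core, and the chain would then be carried through every risky step of a fully linear sequence.

**Plan of the new route**

Feature used: ring carbons C1, C4 and C5 carry oxygen in the 1,2,4-pattern of an alkylhydroquinone, C5 is the alkylated carbon next to the C4 oxygen, and C2=C3 is a former arene bond; the six-membered ring is therefore a benzene ring that is dearomatised, never closed.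
Cuts, backwards: the two Si–O bonds (C1 enol ether, C5 ether); the C4–H bond (ketone of an ortho-quinol); the C5–O bond (hydroxylative dearomatisation of a 2-alkyl-4-silyloxyphenol by a chiral iodyl arene); the aryl–C1′ bond (B-alkyl Suzuki coupling); the C11′–C12′ bond of the chain (copper-catalysed Grignard coupling).
Order: chain (two steps) and bromophenol are joined, the arene is dearomatised with creation of C5 under reagent control, C4 follows under control by C5, and fluoride frees the enone.
No four-membered ring, no alkyne insertion and no enone deconjugation occur: the enone and its oxygen pattern come from the arene, and the chain is made in two steps and joined convergently.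

Key step: step 6

Assumption: the sense of induction of 11 on phenol 9 cannot be derived with certainty, so whichever enantiomer of the reagent forms the (S)-quinol in a trial would be used, each being made the same way from the corresponding enantiomer of the diiodide (SMILES cannot show the axis of 10 and 11).

Step 1
Reactants: 1 (E)-hex-3-en-1-ol
Product: 2 (E)-hex-3-en-1-yl 4-methylbenzenesulfonate
Conditions: TsCl, Et3N, DMAP (cat.), CH2Cl2, 0 °C → rt
Reagents that add atoms: 4-methylbenzenesulfonyl chloride, Cc1ccc(cc1)S(=O)(=O)Cl
Why: O-Sulfonylation (tosylation) of a primary alcohol, which should turn the hydroxyl into a leaving group for the copper-catalysed coupling without touching the (E)-alkene.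

Step 2
Reactants: 3 11-bromoundec-1-ene; 2 (E)-hex-3-en-1-yl 4-methylbenzenesulfonate
Product: 5 (E)-heptadeca-1,14-diene, via undec-10-enylmagnesium bromide 4 (not isolated)
Conditions: 3, Mg, THF, rt; then 2, Li2CuCl4 (3 mol %), THF, −20 °C → rt; aq. NH4Cl
Reagents that add atoms: none
Why: Copper-catalysed alkyl–alkyl cross-coupling of a primary Grignard reagent with a primary tosylate, which should join C11′ to C12′ by substitution at a centre remote from both alkenes, so that the (E) geometry and the terminal vinyl group are kept.

Step 3
Reactants: 6 4-(tert-butyldimethylsilyloxy)phenol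
Product: 7 2-bromo-4-(tert-butyldimethylsilyloxy)phenol
Conditions: NBS (1.0 equiv), i-Pr2NH (10 mol %), CH2Cl2, −20 → 0 °C
Reagents that add atoms: N-bromosuccinimide, O=C1CCC(=O)N1Br
Why: Electrophilic aromatic bromination, in which the free hydroxyl is the stronger director and the para position is blocked, so that bromine should enter ortho to OH and not ortho to the silyloxy group.

Step 4
Reactants: 5 (E)-heptadeca-1,14-diene; 7 2-bromo-4-(tert-butyldimethylsilyloxy)phenol
Product: 9 4-(tert-butyldimethylsilyloxy)-2-[(E)-heptadec-14-enyl]phenol, via B-[(E)-heptadec-14-enyl]-9-BBN 8 (not isolated)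
Conditions: 5 (1.2 equiv), 9-BBN, THF, 0 °C → rt; then 7, Pd(OAc)2 (3 mol %), SPhos (2-dicyclohexylphosphino-2′,6′-dimethoxybiphenyl, 6 mol %), K3PO4 (3 equiv, 3 M aq.), THF, 60 °C
Reagents that add atoms: none
Why: Hydroboration by hindered 9-BBN, which should take only the terminal alkene and put boron on C1, followed by B-alkyl Suzuki–Miyaura coupling with the aryl bromide under a biarylphosphine ligand that tolerates the free phenol, whose phenoxide form also makes the para silyl ether a poor leaving group toward the aqueous base.

Step 5
Reactants: 10 2,2′-diiodo-1,1′-binaphthyl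
Product: 11 2,2′-diiodyl-1,1′-binaphthyl
Conditions: dimethyldioxirane (acetone solution, excess), CH2Cl2, 0 °C → rt; evaporation
Reagents that add atoms: dimethyldioxirane, CC1(C)OO1
Why: Oxygen-atom transfer from the dioxirane to each aryl iodide, which should raise iodine from the monovalent to the pentavalent (iodyl) state under neutral, metal-free conditions that leave the configurationally stable binaphthyl axis untouched.

Step 6
Reactants: 9 4-(tert-butyldimethylsilyloxy)-2-[(E)-heptadec-14-enyl]phenol; 11 2,2′-diiodyl-1,1′-binaphthyl
Product: 12 (S)-4-(tert-butyldimethylsilyloxy)-6-[(E)-heptadec-14-enyl]-6-hydroxycyclohexa-2,4-dien-1-one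
Conditions: 11 (1.0 equiv; enantiomer chosen for (S)-12), THF, −40 → 0 °C; cold aq. NaHCO3; crude 12 used at once
Reagents that add atoms: none
Why: The phenol should exchange onto one pentavalent iodine centre of 11 to give an aryloxy iodane, an oxo ligand then passes from iodine to the ortho carbon that bears the chain ([2,3]-type ligand coupling, iodine going to the trivalent state), and hydrolysis of the O–I bond on work-up frees the 6-hydroxy-2,4-dienone, so that one step breaks the aromaticity and makes the C–O bond of the tertiary carbinol (C5 of the target). The closest known reaction type is the hydroxylative dearomatisation of 2-alkylphenols by iodyl arenes (stabilised IBX), which has an asymmetric version with C2-symmetric biaryl bis(iodyl) reagents of the kind used here. No ring is closed: the carbocycle of the target is the benzene ring of 9, taken over with its three oxygenated carbons and the future C2=C3 bond in place. The one new stereocentre (C6 of 12, C5 of the target) is controlled by the chiral axis of 11, which shields one face of the iodine-bound phenoxy ligand during the oxygen transfer. The step needs oxygen to go to the alkylated ortho carbon and not to the free ortho C–H or the para carbon: delivery from the iodine on the phenol oxygen excludes the para position, and the alkylated ortho carbon is the more electron-rich acceptor, as found for other 2-alkylphenols with one free ortho position. It also needs the quinol to survive as a monomer and the remote alkene to stay intact: the bulky silyloxy group sits on the C4=C5 bond that would be the dienophile in the [4+2] dimerisation typical of such quinols, and iodyl arenes do not attack isolated alkenes at this temperature.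

Step 7
Reactants: 12 (S)-4-(tert-butyldimethylsilyloxy)-6-[(E)-heptadec-14-enyl]-6-hydroxycyclohexa-2,4-dien-1-one
Product: 13 (S)-4-(tert-butyldimethylsilyloxy)-6-[(E)-heptadec-14-enyl]-6-(triethylsilyloxy)cyclohexa-2,4-dien-1-one
Conditions: crude 12, Et3SiOTf, 2,6-lutidine, CH2Cl2, −78 °C
Reagents that add atoms: triethylsilyl trifluoromethanesulfonate, CC[Si](CC)(CC)OS(=O)(=O)C(F)(F)F
Why: Silylation of a tertiary alcohol with a silyl triflate and a hindered pyridine base, fast at −78 °C on a ketone without enolisable hydrogen, which removes the hydroxyl that could direct or chelate a hydride reagent and adds bulk against quinol dimerisation.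

Step 8
Reactants: 13 (S)-4-(tert-butyldimethylsilyloxy)-6-[(E)-heptadec-14-enyl]-6-(triethylsilyloxy)cyclohexa-2,4-dien-1-one
Product: 14 (1R,6S)-4-(tert-butyldimethylsilyloxy)-6-[(E)-heptadec-14-enyl]-6-(triethylsilyloxy)cyclohexa-2,4-dien-1-ol
Conditions: i-Bu2AlH (1.2 equiv), CH2Cl2, −78 °C; aq. potassium sodium tartrate; filtration through Et3N-deactivated silica
Reagents that add atoms: none
Why: 1,2-Reduction of the dienone carbonyl by DIBAL-H, in which hydride should attack anti to the C6–OSiEt3 bond that stands nearly perpendicular to the carbonyl plane (polar Felkin–Anh control, reinforced by the bulk of the silyl ether), so that the new C1 hydroxyl (C4 of the target, R) is cis to the tertiary oxygen.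

Step 9
Reactants: 14 (1R,6S)-4-(tert-butyldimethylsilyloxy)-6-[(E)-heptadec-14-enyl]-6-(triethylsilyloxy)cyclohexa-2,4-dien-1-ol
Product: 15 (4R,5S)-5-[(E)-heptadec-14-enyl]-4,5-dihydroxycyclohex-2-en-1-one
Conditions: HF·pyridine, pyridine, THF, 0 °C → rt; aq. NaHCO3
Reagents that add atoms: none
Why: Fluoride-driven cleavage of both Si–O bonds under buffered conditions, in which the silyl dienol ether should collapse with protonation at C5 of 14 (C6 of the target) to the conjugated enone, the C2=C3 bond and both stereocentres staying untouched, and the tertiary silyl ether is cleaved without a free enolate that could expel the β-oxygen.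

**Compound list**

1 | (E)-hex-3-en-1-ol | CC/C=C/CCO | starting material
2 | (E)-hex-3-en-1-yl 4-methylbenzenesulfonate | CC/C=C/CCOS(=O)(=O)c1ccc(C)cc1 | intermediate
3 | 11-bromoundec-1-ene | C=CCCCCCCCCCBr | starting material
4 | undec-10-enylmagnesium bromide | C=CCCCCCCCCC[Mg]Br | intermediate
5 | (E)-heptadeca-1,14-diene | CC/C=C/CCCCCCCCCCCC=C | intermediate
6 | 4-(tert-butyldimethylsilyloxy)phenol | CC(C)(C)[Si](C)(C)Oc1ccc(O)cc1 | starting material
7 | 2-bromo-4-(tert-butyldimethylsilyloxy)phenol | CC(C)(C)[Si](C)(C)Oc1ccc(O)c(Br)c1 | intermediate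
8 | 9-[(E)-heptadec-14-enyl]-9-borabicyclo[3.3.1]nonane | CC/C=C/CCCCCCCCCCCCCB1C2CCCC1CCC2 | intermediate
9 | 4-(tert-butyldimethylsilyloxy)-2-[(E)-heptadec-14-enyl]phenol | CC/C=C/CCCCCCCCCCCCCc1cc(O[Si](C)(C)C(C)(C)C)ccc1O | intermediate
10 | 2,2′-diiodo-1,1′-binaphthyl | Ic1ccc2ccccc2c1-c1c(I)ccc2ccccc12 | starting material
11 | 2,2′-diiodyl-1,1′-binaphthyl | O=I(=O)c1ccc2ccccc2c1-c1c(I(=O)=O)ccc2ccccc12 | intermediate
12 | (S)-4-(tert-butyldimethylsilyloxy)-6-[(E)-heptadec-14-enyl]-6-hydroxycyclohexa-2,4-dien-1-one | CC/C=C/CCCCCCCCCCCCC[C@]1(O)C=C(O[Si](C)(C)C(C)(C)C)C=CC1=O | intermediate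
13 | (S)-4-(tert-butyldimethylsilyloxy)-6-[(E)-heptadec-14-enyl]-6-(triethylsilyloxy)cyclohexa-2,4-dien-1-one | CC/C=C/CCCCCCCCCCCCC[C@]1(O[Si](CC)(CC)CC)C=C(O[Si](C)(C)C(C)(C)C)C=CC1=O | intermediate
14 | (1R,6S)-4-(tert-butyldimethylsilyloxy)-6-[(E)-heptadec-14-enyl]-6-(triethylsilyloxy)cyclohexa-2,4-dien-1-ol | CC/C=C/CCCCCCCCCCCCC[C@]1(O[Si](CC)(CC)CC)C=C(O[Si](C)(C)C(C)(C)C)C=C[C@H]1O | intermediate
15 | (4R,5S)-5-[(E)-heptadec-14-enyl]-4,5-dihydroxycyclohex-2-en-1-one | CC/C=C/CCCCCCCCCCCCC[C@]1(O)CC(=O)C=C[C@H]1O | target

Total step count: 9 (including the preparation of the iodyl reagent 11).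
Longest linear sequence: 7 steps (steps 1, 2, 4, 6, 7, 8, 9).

**Steps most likely to fail**

1. Step 6. The oxygen transfer may show low enantiofacial discrimination, may go to the unsubstituted ortho carbon (leading on to an ortho-quinone), or the quinol may dimerise by [4+2] addition before it is silylated. The fallback sets out from 5 and comes back at 15. Diene 5 would be hydroborated with 9-BBN and coupled (Pd(OAc)2, SPhos, K3PO4) with commercial 2-bromo-4-methoxyphenol to give 2-[(E)-heptadec-14-enyl]-4-methoxyphenol F1. PhI(OAc)2 in MeOH (0 °C) would dearomatise it at the para position to the quinone monoketal 2-[(E)-heptadec-14-enyl]-4,4-dimethoxycyclohexa-2,5-dien-1-one F2. CBS reduction with (S)-2-methyl-CBS-oxazaborolidine and catecholborane (toluene, −78 °C), the alkylated alkene arm acting as the large group, should give (R)-2-[(E)-heptadec-14-enyl]-4,4-dimethoxycyclohexa-2,5-dien-1-ol F3. Hydroxyl-directed epoxidation (VO(acac)2, t-BuOOH, CH2Cl2, 0 °C) of the trisubstituted C2=C3 bond would place the epoxide oxygen cis to the hydroxyl and give (1R,2R,6R)-1-[(E)-heptadec-14-enyl]-5,5-dimethoxy-7-oxabicyclo[4.1.0]hept-3-en-2-ol F4. Ketal hydrolysis (oxalic acid, acetone/H2O) would give (1R,5R,6R)-6-[(E)-heptadec-14-enyl]-5-hydroxy-7-oxabicyclo[4.1.0]hept-3-en-2-one F5, and SmI2 (THF/MeOH, −90 °C) would cleave the C–O bond α to the ketone of this α,β-epoxy ketone to give 15. In this sequence the absolute configuration would come from the CBS step and the cis-diol from the directed epoxidation.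

2. Step 8. Hydride may be delivered syn to the silyloxy group, which would give the trans-diol, or in conjugate fashion. The fallback sets out from 13 and comes back at 14; no new compound is made (F0). Substrate control would be replaced by reagent control: CBS reduction of 13 with a 2-methyl-CBS-oxazaborolidine and catecholborane at −78 °C, using the catalyst enantiomer whose facial preference is matched with attack anti to the silyloxy group (to be found in a trial with both enantiomers). The minor diastereomer would be removed on deactivated silica.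

3. Step 9. Ionisation of the tertiary C–O bond, which is activated by the dienol ether, or β-elimination once the ketone is free, may lead to re-aromatisation faster than clean unmasking. The fallback sets out from 13 and comes back at 15. The silyl dienol ether would be exchanged for a dimethyl ketal before the carbinol is made: 13 with MeOH, HC(OMe)3 and pyridinium p-toluenesulfonate (0 °C) should give (S)-6-[(E)-heptadec-14-enyl]-4,4-dimethoxy-6-(triethylsilyloxy)cyclohex-2-en-1-one F6. Reduction with i-Bu2AlH (CH2Cl2, −78 °C), again by attack anti to the silyloxy group, would give (1R,6S)-6-[(E)-heptadec-14-enyl]-4,4-dimethoxy-6-(triethylsilyloxy)cyclohex-2-en-1-ol F7, in which the tertiary C–O bond is no longer allylic. Aqueous HF in MeCN (0 °C) would then hydrolyse the ketal and cleave the silyl ether to 15.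

**Further compounds**

F1 | step 6 | 2-[(E)-heptadec-14-enyl]-4-methoxyphenol | CC/C=C/CCCCCCCCCCCCCc1cc(OC)ccc1O
F2 | step 6 | 2-[(E)-heptadec-14-enyl]-4,4-dimethoxycyclohexa-2,5-dien-1-one | CC/C=C/CCCCCCCCCCCCCC1=CC(OC)(OC)C=CC1=O
F3 | step 6 | (R)-2-[(E)-heptadec-14-enyl]-4,4-dimethoxycyclohexa-2,5-dien-1-ol | CC/C=C/CCCCCCCCCCCCCC1=CC(OC)(OC)C=C[C@H]1O
F4 | step 6 | (1R,2R,6R)-1-[(E)-heptadec-14-enyl]-5,5-dimethoxy-7-oxabicyclo[4.1.0]hept-3-en-2-ol | CC/C=C/CCCCCCCCCCCCC[C@]12O[C@H]1C(OC)(OC)C=C[C@H]2O
F5 | step 6 | (1R,5R,6R)-6-[(E)-heptadec-14-enyl]-5-hydroxy-7-oxabicyclo[4.1.0]hept-3-en-2-one | CC/C=C/CCCCCCCCCCCCC[C@]12O[C@H]1C(=O)C=C[C@H]2O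
F0 | step 8 | none | none
F6 | step 9 | (S)-6-[(E)-heptadec-14-enyl]-4,4-dimethoxy-6-(triethylsilyloxy)cyclohex-2-en-1-one | CC/C=C/CCCCCCCCCCCCC[C@]1(O[Si](CC)(CC)CC)CC(OC)(OC)C=CC1=O
F7 | step 9 | (1R,6S)-6-[(E)-heptadec-14-enyl]-4,4-dimethoxy-6-(triethylsilyloxy)cyclohex-2-en-1-ol | CC/C=C/CCCCCCCCCCCCC[C@]1(O[Si](CC)(CC)CC)CC(OC)(OC)C=C[C@H]1O
A1 | direct plan | 3-(tert-butyldimethylsilyloxy)-3-[(E)-heptadec-14-enyl]cyclobutan-1-one | CC/C=C/CCCCCCCCCCCCCC1(O[Si](C)(C)C(C)(C)C)CC(=O)C1
A2 | direct plan | (R)-5-(tert-butyldimethylsilyloxy)-5-[(E)-heptadec-14-enyl]cyclohex-2-en-1-one | CC/C=C/CCCCCCCCCCCCC[C@]1(O[Si](C)(C)C(C)(C)C)CC(=O)C=CC1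
A3 | direct plan | (S)-5-[(E)-heptadec-14-enyl]-5-hydroxycyclohex-3-en-1-one | CC/C=C/CCCCCCCCCCCCC[C@]1(O)CC(=O)CC=C1
A4 | direct plan | (1R,5S,6R)-5-[(E)-heptadec-14-enyl]-5-hydroxy-7-oxabicyclo[4.1.0]heptan-3-one | CC/C=C/CCCCCCCCCCCCC[C@]1(O)CC(=O)C[C@H]2O[C@@H]12
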